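**Retrosynthetic overview**
1. Feature: C4 of ring C (eudesmane numbering) is a fully substituted carbon with CH3, the ring B aryloxy oxygen and two carbon arms (C3, C5). It is the carbinol carbon of (R)-linalool, whose vinyl group becomes C5–C6 and whose chain becomes C3–C2–C1.
2. Target ⇒ dibromo cis-octalone 20 by desilylation, removal of the C1 oxygen, two Stille allylations, and hydrogenation of C6=C7 directed from a C1 hydroxyl (sets C7).
3. 20 ⇒ trienone 19 by intramolecular Diels–Alder (bonds C5–C10 and C8–C9). Rings C and D close together and last; rings A and B are bought as arenes.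
4. 19 ⇒ linalool aryl ether: the diene by cross-metathesis with a vinyl ketone and Wittig methylenation, C1 by glycol cleavage, isopropenyl addition and oxidation.
5. Aryl ether ⇒ 4-bromo-2,6-difluorobenzaldehyde by two SNAr steps (4-bromophenol first, linalool second and cold) and a Dakin-type oxidation of the formyl group to the ring B phenol.

Key step: step 14

Remark: eudesmane numbering is used for the decalin carbons; ring A is the 4-allylphenoxy arene, ring B the central arene, ring C the carbocycle C1–C5/C10, ring D the carbocycle C5–C10; the target SMILES is read as the cis-fused (4R,5S,7R,10R) isomer with CH3-4, H-5, CH3-10 and the C7 side chain on one face (β) and the aryloxy group on the other (α).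

**Step 1**
Reactants: 1 4-bromo-2,6-difluorobenzaldehyde; 2 4-bromophenol
Product: 3 4-bromo-2-(4-bromophenoxy)-6-fluorobenzaldehyde
Conditions: K2CO3, DMF, 0 °C → rt
Reagents that add atoms: none
Why: SNAr of the phenoxide at a fluorine ortho to the formyl group; the aryloxy group then deactivates the ring enough for the second fluorine to survive at room temperature.

**Step 2**
Reactants: 3 4-bromo-2-(4-bromophenoxy)-6-fluorobenzaldehyde; 4 (R)-linalool
Product: 5 4-bromo-2-(4-bromophenoxy)-6-{[(3R)-3,7-dimethylocta-1,6-dien-3-yl]oxy}benzaldehyde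
Conditions: KN(SiMe3)2, THF, −40 °C; then 3, → 0 °C
Reagents that add atoms: none
Why: SNAr of the remaining ortho fluorine by the potassium tertiary alkoxide in the cold, placed after the warmer phenoxide step so that the tertiary allylic aryl ether is never heated towards an aromatic Claisen shift; the C–O bond of linalool is untouched, so C4 stays (R).

**Step 3**
Reactants: 5
Product: 6 4-bromo-2-(4-bromophenoxy)-6-{[(3R)-6,7-dihydroxy-3,7-dimethyloct-1-en-3-yl]oxy}benzaldehyde (both epimers at the secondary carbinol)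
Conditions: K2OsO4·2H2O (cat.), N-methylmorpholine N-oxide, acetone–H2O, 0 °C
Reagents that add atoms: N-methylmorpholine N-oxide, C[N+]1([O-])CCOCC1; water, O
Why: Upjohn dihydroxylation picks the electron-rich trisubstituted alkene over the hindered, oxygen-deactivated vinyl group; the new carbinol centre is formed as both epimers and disappears in step 11.

**Step 4**
Reactants: 6
Product: 8 4-bromo-2-(4-bromophenoxy)-6-{[(3R)-6,7-dihydroxy-3,7-dimethyloct-1-en-3-yl]oxy}phenol, via aryl formate 7 (not isolated)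
Conditions: 3-chloroperoxybenzoic acid, NaHCO3, CH2Cl2, 0 °C → rt; then K2CO3 (cat.), MeOH, rt
Reagents that add atoms: 3-chloroperoxybenzoic acid, OOC(=O)c1cccc(Cl)c1
Why: Baeyer–Villiger oxidation of the electron-rich 2,6-dioxygenated benzaldehyde with aryl migration (Dakin-type) followed by methanolysis of the formate; the peracid-sensitive alkene is already a diol.

**Step 5**
Reactants: 8
Product: 9 SEM ether of 8, (6R)-6-[5-bromo-3-(4-bromophenoxy)-2-{[2-(trimethylsilyl)ethoxy]methoxy}phenoxy]-2,6-dimethyloct-7-ene-2,3-diol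
Conditions: 2-(trimethylsilyl)ethoxymethyl chloride, K2CO3, DMF, 0 °C → rt
Reagents that add atoms: 2-(trimethylsilyl)ethoxymethyl chloride, C[Si](C)(C)CCOCCl
Why: Williamson alkylation of the phenoxide, the only hydroxyl acidic enough for K2CO3, masks the phenol against periodate and organometallic reagents.

**Step 6**
Reactants: 9
Product: 10 2,3-bis(trimethylsilyl) ether of 9
Conditions: N-(trimethylsilyl)imidazole, CH2Cl2, rt
Reagents that add atoms: N-(trimethylsilyl)imidazole, C[Si](C)(C)n1ccnc1
Why: Neutral silylation caps both hydroxyls, so that no alkoxide can add in a 6-exo oxa-Michael sense to the enone of step 9 or under the basic ylide of step 10.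

**Step 7**
Reactants: 11 3-hydroxy-3-methylbutan-2-one
Product: 12 4-hydroxy-4-methylpent-1-en-3-one
Conditions: (CH2O)n, i-Pr2NH2 CF3CO2, THF, reflux
Reagents that add atoms: paraformaldehyde (as formaldehyde), C=O
Why: Mannich-type α-methylenation of a methyl ketone that has a single enolisable position.

**Step 8**
Reactants: 12
Product: 13 4-methyl-4-(triethylsilyloxy)pent-1-en-3-one
Conditions: Et3SiOTf, 2,6-lutidine, CH2Cl2, −78 → 0 °C
Reagents that add atoms: triethylsilyl trifluoromethanesulfonate, CC[Si](CC)(CC)OS(=O)(=O)C(F)(F)F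
Why: Silyl triflate silylation of the hindered tertiary alcohol; the ether later keeps this hydroxyl from steering the iridium catalyst of step 16.

**Step 9**
Reactants: 10; 13
Product: 14 E enone, (4E,6R)-6-[5-bromo-3-(4-bromophenoxy)-2-(SEM-oxy)phenoxy]-2,6,10-trimethyl-2-(triethylsilyloxy)-9,10-bis(trimethylsilyloxy)undec-4-en-3-one
Conditions: second-generation Hoveyda–Grubbs catalyst RuCl2(H2IMes)(=CH-C6H4-2-OiPr) (10 mol %), 13 (4 equiv), CH2Cl2, 40 °C
Reagents that add atoms: none
Why: Olefin cross-metathesis of a hindered allylic-quaternary vinyl group with an excess of a vinyl ketone is a known selective pairing and gives the E enone; 10 has no second alkene, so ring-closing metathesis cannot compete.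

**Step 10**
Reactants: 14
Product: 15 E diene, 14 with the ketone C=O replaced by C=CH2 (C5=C6–C7(=C8H2)–C11)
Conditions: Ph3PCH3Br, KOt-Bu, THF, 0 → 40 °C
Reagents that add atoms: methyltriphenylphosphonium bromide, C[P+](c1ccccc1)(c1ccccc1)c1ccccc1.[Br-]
Why: Wittig methylenation of the non-enolisable conjugated ketone gives the 2-substituted E diene without touching the silyl ethers.

**Step 11**
Reactants: 15
Product: 17 (4R,5E)-4-[5-bromo-3-(4-bromophenoxy)-2-(SEM-oxy)phenoxy]-4,8-dimethyl-7-methylidene-8-(triethylsilyloxy)non-5-enal, via diene diol 16 (not isolated)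
Conditions: K2CO3, MeOH, rt; then NaIO4, THF–pH 7 buffer, 0 °C → rt
Reagents that add atoms: none
Why: Carbonate methanolysis removes only the trimethylsilyl ethers and buffered periodate glycol cleavage gives the C1 aldehyde under neutral conditions that spare the acid-labile dienyl aryl ether.

**Step 12**
Reactants: 17
Product: 18 (6R,7E)-6-[5-bromo-3-(4-bromophenoxy)-2-(SEM-oxy)phenoxy]-2,6,10-trimethyl-9-methylidene-10-(triethylsilyloxy)undeca-1,7-dien-3-ol (both C3 epimers)
Conditions: CH2=C(CH3)MgBr, THF, −78 °C; aq. NH4Cl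
Reagents that add atoms: isopropenylmagnesium bromide, CC(=C)[Mg]Br
Why: Grignard 1,2-addition to the only carbonyl group; the carbinol epimers converge in step 13.

**Step 13**
Reactants: 18
Product: 19 trienone, (6R,7E)-6-[5-bromo-3-(4-bromophenoxy)-2-(SEM-oxy)phenoxy]-2,6,10-trimethyl-9-methylidene-10-(triethylsilyloxy)undeca-1,7-dien-3-one
Conditions: Dess–Martin periodinane, NaHCO3, CH2Cl2, 0 °C; used at once
Reagents that add atoms: none
Why: Buffered Dess–Martin oxidation of the allylic alcohol unveils the isopropenyl ketone dienophile without acid.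

**Step 14**
Reactants: 19
Product: 20 cis-fused octalone, (4R,5S,10R)-4-[5-bromo-3-(4-bromophenoxy)-2-(SEM-oxy)phenoxy]-4,10-dimethyl-7-[2-(triethylsilyloxy)propan-2-yl]-octal-6-en-1-one (CH3-4, H-5 and CH3-10 on one face)
Conditions: PhMe (0.01 M), 2,6-di-tert-butyl-4-methylphenol (cat.), 60 °C, dark
Reagents that add atoms: none
Why: Thermal, concerted but asynchronous intramolecular [4+2] cycloaddition of the E diene (C5–C8) with the isopropenyl ketone (C9=C10), the known behaviour of 1,7,9-decatrien-3-ones whose tether ketone is conjugated with the dienophile. Ring D closes as the cyclohexene of the [4+2] (bonds C8–C9 and C5–C10), and ring C closes at the same time as the six-membered tether ring through the C5–C10 bond (fused mode, tether on the diene terminus). C10 is set relative to C5 by the endo position of the tether carbonyl under the diene, which leaves CH3-10 exo and cis to H-5 (cis fusion); suprafacial addition to the E alkene fixes H-5. C5 is set relative to C4 by the rotamer about C4–C5: the tether holds C3 on the enone side, the C4–O bond stands perpendicular to the diene and anti to the incoming enone (the usual preference of dienes with an allylic oxygen), and the C4 methyl lies in the diene plane next to H-5, so CH3-4 ends cis and the aryloxy group trans to H-5 and CH3-10. The step therefore needs endo selectivity and this diene face; the conjugated tether ketone secures the first, and the second rests on the anti-oxygen preference together with the long, late-forming C5–C10 bond, which keeps the contact between CH3-4 and the exo CH3-10 small. The temperature stays far below that of an aromatic Claisen shift of the tertiary dienyl aryl ether, and no Lewis acid is used because the ether would ionise.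

**Step 15**
Reactants: 20
Product: 21 (1S,4R,5S,10R)-1α-alcohol of 20 (OH trans to CH3-10)
Conditions: NaBH4, MeOH–THF, 0 °C
Reagents that add atoms: none
Why: Hydride reduction by axial attack on the β face in the conformer with C9 axial on ring C (C9 screens the α face) should give the equatorial 1α-alcohol; any 1β epimer is returned to 20 with the reagent of step 13.

**Step 16**
Reactants: 21
Product: 22 (1S,4R,5S,7R,10R)-decalin alcohol, 21 with C6–C7 saturated and the C7 side chain β
Conditions: [Ir(cod)(PCy3)(py)]PF6 (10 mol %), H2 (1 atm), CH2Cl2, 0 °C → rt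
Reagents that add atoms: none
Why: Hydroxyl-directed homogeneous hydrogenation: in the conformer with C1 axial on ring D the 1α-OH lies under the C6=C7 alkene, binds the cationic iridium and delivers H2 to the α face, which makes H-7 α and the side chain β (cis to CH3-10 and H-5); aryl bromides and silyl ethers are inert.

**Step 17**
Reactants: 22
Product: 23 diallyl alcohol, 22 with both Br replaced by CH2CH=CH2
Conditions: CH2=CHCH2SnBu3 (3 equiv), Pd(PPh3)4 (10 mol %), PhMe, 100 °C
Reagents that add atoms: allyltributylstannane, C=CC[Sn](CCCC)(CCCC)CCCC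
Why: Double Stille coupling of the two aryl bromides, placed after the hydrogenation (which would reduce allyl groups) and before the tin hydride step (which would reduce aryl bromides).

**Step 18**
Reactants: 23
Product: 25 O-(C1) S-methyl xanthate of 23, via sodium xanthate 24 (not isolated)
Conditions: NaH, THF, 0 °C; CS2; then MeI, rt
Reagents that add atoms: carbon disulfide, S=C=S; iodomethane, CI
Why: Xanthate ester formation from the secondary alkoxide prepares the C1 oxygen for radical removal.

**Step 19**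
Reactants: 25
Product: 26 (4R,5S,7R,10R)-bis-protected target, C1 now CH2
Conditions: Bu3SnH, azobisisobutyronitrile (cat.), PhMe, 90 °C
Reagents that add atoms: none
Why: Barton–McCombie deoxygenation removes the C1 oxygen once it has served as activating group and directing group; allyl arenes, ethers and silyl groups tolerate the tin radical chain.

**Step 20**
Reactants: 26
Product: 27 target, CNP0254037.2
Conditions: Bu4NF, THF–DMPU, 60 °C; aq. NH4Cl
Reagents that add atoms: none
Why: Fluoride desilylation cleaves the tertiary triethylsilyl ether and, by attack at silicon and fragmentation, the SEM ether, releasing the tertiary alcohol and the ring B phenol.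

**Compound list**
1 | 4-bromo-2,6-difluorobenzaldehyde | O=Cc1c(F)cc(Br)cc1F | starting material
2 | 4-bromophenol | Oc1ccc(Br)cc1 | starting material
3 | 4-bromo-2-(4-bromophenoxy)-6-fluorobenzaldehyde | O=Cc1c(F)cc(Br)cc1Oc1ccc(Br)cc1 | intermediate
4 | (R)-linalool | O[C@](C=C)(C)CCC=C(C)C | starting material
5 | linalyl aryl ether aldehyde | Brc1ccc(Oc2cc(Br)cc(O[C@](C=C)(C)CCC=C(C)C)c2C=O)cc1 | intermediate
6 | diol aldehyde (carbinol epimers) | Brc1ccc(Oc2cc(Br)cc(O[C@](C=C)(C)CCC(O)C(C)(C)O)c2C=O)cc1 | intermediate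
7 | aryl formate of 8 | Brc1ccc(Oc2cc(Br)cc(O[C@](C=C)(C)CCC(O)C(C)(C)O)c2OC=O)cc1 | intermediate (not isolated)
8 | ring B phenol diol | Brc1ccc(Oc2cc(Br)cc(O[C@](C=C)(C)CCC(O)C(C)(C)O)c2O)cc1 | intermediate
9 | SEM ether diol | Brc1ccc(Oc2cc(Br)cc(O[C@](C=C)(C)CCC(O)C(C)(C)O)c2OCOCC[Si](C)(C)C)cc1 | intermediate
10 | bis(trimethylsilyl) ether of 9 | Brc1ccc(Oc2cc(Br)cc(O[C@](C=C)(C)CCC(O[Si](C)(C)C)C(C)(C)O[Si](C)(C)C)c2OCOCC[Si](C)(C)C)cc1 | intermediate
11 | 3-hydroxy-3-methylbutan-2-one | CC(=O)C(C)(C)O | starting material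
12 | 4-hydroxy-4-methylpent-1-en-3-one | C=CC(=O)C(C)(C)O | intermediate
13 | 4-methyl-4-(triethylsilyloxy)pent-1-en-3-one | C=CC(=O)C(C)(C)O[Si](CC)(CC)CC | intermediate
14 | E enone | Brc1ccc(Oc2cc(Br)cc(O[C@](/C=C/C(=O)C(C)(C)O[Si](CC)(CC)CC)(C)CCC(O[Si](C)(C)C)C(C)(C)O[Si](C)(C)C)c2OCOCC[Si](C)(C)C)cc1 | intermediate
15 | E diene bis(trimethylsilyl) ether | Brc1ccc(Oc2cc(Br)cc(O[C@](/C=C/C(=C)C(C)(C)O[Si](CC)(CC)CC)(C)CCC(O[Si](C)(C)C)C(C)(C)O[Si](C)(C)C)c2OCOCC[Si](C)(C)C)cc1 | intermediate
16 | diene diol | Brc1ccc(Oc2cc(Br)cc(O[C@](/C=C/C(=C)C(C)(C)O[Si](CC)(CC)CC)(C)CCC(O)C(C)(C)O)c2OCOCC[Si](C)(C)C)cc1 | intermediate (not isolated)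
17 | diene aldehyde | Brc1ccc(Oc2cc(Br)cc(O[C@](/C=C/C(=C)C(C)(C)O[Si](CC)(CC)CC)(C)CCC=O)c2OCOCC[Si](C)(C)C)cc1 | intermediate
18 | isopropenyl carbinol (epimers) | Brc1ccc(Oc2cc(Br)cc(O[C@](/C=C/C(=C)C(C)(C)O[Si](CC)(CC)CC)(C)CCC(O)C(C)=C)c2OCOCC[Si](C)(C)C)cc1 | intermediate
19 | trienone (cycloaddition precursor) | Brc1ccc(Oc2cc(Br)cc(O[C@](/C=C/C(=C)C(C)(C)O[Si](CC)(CC)CC)(C)CCC(=O)C(C)=C)c2OCOCC[Si](C)(C)C)cc1 | intermediate
20 | cis-fused octalone (cycloadduct) | Brc1ccc(Oc2cc(Br)cc(O[C@]3(C)CCC(=O)[C@]4(C)CCC(C(C)(C)O[Si](CC)(CC)CC)=C[C@@H]43)c2OCOCC[Si](C)(C)C)cc1 | intermediate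
21 | 1α-alcohol | Brc1ccc(Oc2cc(Br)cc(O[C@]3(C)CC[C@H](O)[C@]4(C)CCC(C(C)(C)O[Si](CC)(CC)CC)=C[C@@H]43)c2OCOCC[Si](C)(C)C)cc1 | intermediate
22 | saturated 1α-alcohol | Brc1ccc(Oc2cc(Br)cc(O[C@]3(C)CC[C@H](O)[C@]4(C)CC[C@@H](C(C)(C)O[Si](CC)(CC)CC)C[C@@H]43)c2OCOCC[Si](C)(C)C)cc1 | intermediate
23 | diallyl alcohol | C=CCc1ccc(Oc2cc(CC=C)cc(O[C@]3(C)CC[C@H](O)[C@]4(C)CC[C@@H](C(C)(C)O[Si](CC)(CC)CC)C[C@@H]43)c2OCOCC[Si](C)(C)C)cc1 | intermediate
24 | sodium xanthate | C=CCc1ccc(Oc2cc(CC=C)cc(O[C@]3(C)CC[C@H](OC(=S)[S-])[C@]4(C)CC[C@@H](C(C)(C)O[Si](CC)(CC)CC)C[C@@H]43)c2OCOCC[Si](C)(C)C)cc1.[Na+] | intermediate (not isolated)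
25 | S-methyl xanthate | C=CCc1ccc(Oc2cc(CC=C)cc(O[C@]3(C)CC[C@H](OC(=S)SC)[C@]4(C)CC[C@@H](C(C)(C)O[Si](CC)(CC)CC)C[C@@H]43)c2OCOCC[Si](C)(C)C)cc1 | intermediate
26 | bis-protected target | C=CCc1ccc(Oc2cc(CC=C)cc(O[C@]3(C)CCC[C@]4(C)CC[C@@H](C(C)(C)O[Si](CC)(CC)CC)C[C@@H]43)c2OCOCC[Si](C)(C)C)cc1 | intermediate
27 | CNP0254037.2 | C=CCc1ccc(Oc2cc(CC=C)cc(O[C@]3(C)CCC[C@]4(C)CC[C@@H](C(C)(C)O)C[C@@H]43)c2O)cc1 | target

**Step count and risks**
Total step count: 20. Longest linear sequence: 18 steps (steps 1–6 and 9–20, from 1 to 27).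

Steps most likely to fail:

1. Step 14 (key step). The cycloaddition may take the other diene face (C4 methyl anti to the enone, aryloxy group in the diene plane), which the contact between CH3-4 and the exo CH3-10 favours and which would give the C4-epimeric cis adduct; exo addition would give trans-fused material. Fallback: make C5 and C10 in separate events. From 17, vinylmagnesium bromide gives the vinyl carbinol F1 and Dess–Martin oxidation gives the vinyl ketone F2. F2 has no methyl on the dienophile, so the opposing contact is absent, and it should cyclise at room temperature to the C10–H octalones F3. Both ring fusions are usable because C10 is enolisable. Me3SiCl/Et3N/DMF gives the more substituted trimethylsilyl enol ether F4, and MeLi then MeI methylates C10 on the face cis to H-5, the pseudo-axial aryloxy group at C4 screening the other face. This returns to the route at 20.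

2. Step 16. Binding of the iridium to the remote (bishomoallylic) hydroxyl may be too weak, and undirected addition of hydrogen to the convex β face would give the C7 epimer; a radical hydrogen-atom-transfer reduction is expected to have the same bias. Fallback: deliver the hydride covalently from the same hydroxyl. From 21, (HMe2Si)2NH gives the dimethylsilyl ether F5. Intramolecular hydrosilylation with Pt2[(CH2=CHSiMe2)2O]3 adds Si to C6 and H to C7 on the α face, giving the cyclic siloxane F6. Tamao–Fleming oxidation (H2O2, KF, KHCO3) gives the 1α,6α-diol F7, Stille allylation as in step 17 gives the diallyl diol F8, and xanthate formation as in step 18 gives the bis-xanthate F9. Bu3SnH then removes both oxygens and returns to the route at 26.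

3. Step 9. The hindered allylic-quaternary vinyl group may initiate slowly, so that homodimerisation of 13 and catalyst decay outrun the cross-metathesis. Fallback: build the enone by aldol condensation. From 10, ozonolysis of its only alkene (O3, CH2Cl2, −78 °C; PPh3) gives the α-aryloxy aldehyde F10, which has no α-hydrogen. The lithium enolate (lithium diisopropylamide, THF, −78 °C) of the triethylsilyl ether F11 of 11, which has one enolisable position, adds to give the aldol F12. Mesylation and elimination (MsCl, Et3N; then DBU) give the E enone and return to the route at 14.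

**Further compounds**
F1 | step 14 | vinyl carbinol | Brc1ccc(Oc2cc(Br)cc(O[C@](/C=C/C(=C)C(C)(C)O[Si](CC)(CC)CC)(C)CCC(O)C=C)c2OCOCC[Si](C)(C)C)cc1
F2 | step 14 | vinyl ketone | Brc1ccc(Oc2cc(Br)cc(O[C@](/C=C/C(=C)C(C)(C)O[Si](CC)(CC)CC)(C)CCC(=O)C=C)c2OCOCC[Si](C)(C)C)cc1
F3 | step 14 | C10–H octalones (both ring fusions) | Brc1ccc(Oc2cc(Br)cc(O[C@]3(C)CCC(=O)C4CCC(C(C)(C)O[Si](CC)(CC)CC)=C[C@@H]43)c2OCOCC[Si](C)(C)C)cc1
F4 | step 14 | trimethylsilyl enol ether (C1=C10) | Brc1ccc(Oc2cc(Br)cc(O[C@]3(C)CCC(O[Si](C)(C)C)=C4CCC(C(C)(C)O[Si](CC)(CC)CC)=C[C@@H]43)c2OCOCC[Si](C)(C)C)cc1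
F5 | step 16 | dimethylsilyl ether of 21 | Brc1ccc(Oc2cc(Br)cc(O[C@]3(C)CC[C@H](O[SiH](C)C)[C@]4(C)CCC(C(C)(C)O[Si](CC)(CC)CC)=C[C@@H]43)c2OCOCC[Si](C)(C)C)cc1
F6 | step 16 | cyclic siloxane (Si on O1 and C6) | Brc1ccc(Oc2cc(Br)cc(O[C@]3(C)CC[C@@H]4O[Si](C)(C)[C@H]5[C@H](C(C)(C)O[Si](CC)(CC)CC)CC[C@]4(C)[C@@H]35)c2OCOCC[Si](C)(C)C)cc1
F7 | step 16 | 1α,6α-diol | Brc1ccc(Oc2cc(Br)cc(O[C@]3(C)CC[C@H](O)[C@]4(C)CC[C@@H](C(C)(C)O[Si](CC)(CC)CC)[C@H](O)[C@@H]43)c2OCOCC[Si](C)(C)C)cc1
F8 | step 16 | diallyl diol | C=CCc1ccc(Oc2cc(CC=C)cc(O[C@]3(C)CC[C@H](O)[C@]4(C)CC[C@@H](C(C)(C)O[Si](CC)(CC)CC)[C@H](O)[C@@H]43)c2OCOCC[Si](C)(C)C)cc1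
F9 | step 16 | bis-xanthate | C=CCc1ccc(Oc2cc(CC=C)cc(O[C@]3(C)CC[C@H](OC(=S)SC)[C@]4(C)CC[C@@H](C(C)(C)O[Si](CC)(CC)CC)[C@H](OC(=S)SC)[C@@H]43)c2OCOCC[Si](C)(C)C)cc1
F10 | step 9 | α-aryloxy aldehyde | Brc1ccc(Oc2cc(Br)cc(O[C@](C=O)(C)CCC(O[Si](C)(C)C)C(C)(C)O[Si](C)(C)C)c2OCOCC[Si](C)(C)C)cc1
F11 | step 9 | 3-methyl-3-(triethylsilyloxy)butan-2-one | CC(=O)C(C)(C)O[Si](CC)(CC)CC
F12 | step 9 | aldol (β-hydroxy ketone, epimers) | Brc1ccc(Oc2cc(Br)cc(O[C@](C(O)CC(=O)C(C)(C)O[Si](CC)(CC)CC)(C)CCC(O[Si](C)(C)C)C(C)(C)O[Si](C)(C)C)c2OCOCC[Si](C)(C)C)cc1
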